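The runs stem from a simulated flask for substances that don't exist; the scatter is artificial.

How long should this flask stir before first product peaks, how high does the peak stand, and when does it pass the asked level?

the same everywhere: solid substrate 16 mM

|  | partner | remark | time |
|---|---|---|---|
| gamma | 2.5 equiv (fed, over 15 min) | the very flask that is asked about, followed so far |  |
| epsilon | 1.7 equiv (fed, over 15 min) | run made earlier |  |
| flask | 2.50 equiv (fed, over 15 min) |  | 10 h |

| run | time / h | first product / % | solid substrate / % |
|---|---|---|---|
| gamma | 0.333 | 13.4 | 71.5 |
| gamma | 0.500 | 20.6 | 58.0 |
| gamma | 0.667 | 27.0 | 45.0 |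
| gamma | 1.00 | 36.0 | 18.6 |
| gamma | 1.33 | 40.7 | 1.0 |
| gamma | 2.00 | 30.9 | 0 |
| gamma | 3.00 | 22.0 | 1.7 |
| epsilon | 0.333 | 12.5 | 72.6 |
| epsilon | 0.500 | 20.1 | 62.2 |
| epsilon | 0.833 | 32.7 | 35.9 |
| epsilon | 1.00 | 36.8 | 24.2 |
| epsilon | 2.00 | 47.4 | 2.0 |
| epsilon | 2.50 | 46.0 | 0 |
| epsilon | 4.00 | 39.6 | 0.8 |

(readings scatter by 1 percentage point)

- given per volume of solution although it is solid: solid substrate
- the earlier runs were read with a standard deviation of 1 percentage point
- candidate steps: starting material + partner -> other mono adduct; solid substrate <-> starting material; partner + first product -> double product; partner + other mono adduct -> double product; starting material + partner -> first product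
- at the start none of the solid substrate is in solution

- the best time, 10 h at the latest, for first product
- the amount of first product, in percent of the solid substrate charged, at that time
- the first time at which first product reaches 30%, in the same percent

I order the clocks of gamma, which is this very flask, starting with the feed of 15 min. Slower is the dissolving: solid substrate falls steadily at 0.793 h⁻¹ in fractions of its charge, which gives a dissolving time of 1.26 h. So the feed of partner is over while solid is still feeding the solution. Over the early readings, first product gains 51.3% of what the solid loses; I call this share f.

Slower again is the loss of first product. Once solid substrate reads 0% at 2.00 h, first product in gamma falls, and read as pseudo-first-order up to 3.00 h it has a lifetime of 2.94 h. In epsilon, with less partner, first product falls between its last readings at 0.0999 h⁻¹ against 0.340 h⁻¹ in gamma, so I assume that loss to be proportional to c(partner).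

Now I join the two ends. The exposure number is Θ = 0.428, the dissolving time divided by the lifetime of first product. In gamma the readings of first product climb up to 1.33 h, where solid substrate reads 1.0%, and are lower at 2.00 h, so I put the peak near 1.26 h. Taking f as the supply, though it is read net of early loss, and this late lifetime for the whole climb, a steady supply against first-order loss gives me a peak of f(1 − exp(−Θ))/Θ = 41.7%. Interpolating the readings, I expect the asked level at 0.778 h.

The forecast, holding that “the maximum should sit right around solid exhaustion”, gives 1.3 h, 41.5% and 0.77 h.

The flask gives 1.31 h, 42.6% and 0.776 h.

    starting material + partner → other mono adduct (k = 1.61 L mol⁻¹ min⁻¹)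
    solid substrate ⇌ starting material, rate k2*(cs2 - [starting material]) while solid is left; crystals form when [starting material] > cs2 (solubility = 5.40 mM, k = 0.0510 min⁻¹)
    partner + first product → double product (k = 0.604 L mol⁻¹ min⁻¹)
    partner + other mono adduct → double product (k = 2.17 L mol⁻¹ min⁻¹)
    starting material + partner → first product (k = 4.98 L mol⁻¹ min⁻¹)

At 0.596 h in this flask, starting material has a half-life of 0.076 h by conversion into first product, shorter than the 0.62 h of first product by conversion into double product. Next, a neighbour flask holds 64 mM of solid substrate at equal equivalents. If the dissolving rate per volume holds and the lifetime shrinks to a quarter with c(partner), I reckon its dissolving time at 5.04 h and its Θ at 6.85, and the same expression gives 7.48%. Its computed best is 8.86%.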